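Readings and results were generated by integration with made-up constants, noise included.

| setting | maple | alder | flask |
|---|---|---|---|
| starting material | 39 mM | 39 mM | 39 mM |
| reagent | 97.5 mM (fed, over 50 h) | 150 mM (fed, over 50 h) | 97.5 mM (fed, over 50 h) |
| protic impurity | 1.95 mM | 1.95 mM | 1.95 mM |
| remark | the very flask that is asked about, followed so far | run made earlier |  |
| time |  |  | 15 d |

maple run (percent of the starting material charged)

| time / h | starting material / % | target / % |
|---|---|---|
| 3.00 | 97 | 2 |
| 5.00 | 90 | 7 |
| 8.00 | 84 | 8 |
| 12.0 | 78 | 17 |
| 20.0 | 55 | 27 |
| 30.0 | 39 | 38 |
| 40.0 | 23 | 48 |

alder run (percent of the starting material charged)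

| time / d | starting material / % | target / % |
|---|---|---|
| 0.625 | 61 | 27 |
| 1.67 | 15 | 54 |
| 3.00 | 11 | 55 |
| 5.00 | 9 | 57 |
| 6.00 | 7 | 56 |
| 8.00 | 10 | 55 |
| 10.0 | 13 | 59 |

(each reading ± 2 percentage points)

- which holds at 15 d: what has brought the reaction to rest, or that it has not come to rest (all of the starting material has reacted / forward and back rates have come level / it is still moving / the reagent has run out first)
- share of the starting material used up at 15 d
- target at 15 d, in percent of the starting material charged
- isomer of the product at 15 d, in percent of the starting material charged

- the analysis behind the earlier runs scatters by 2 percentage points, standard deviation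
- the reaction counts as stopped when no species that holds the starting material changes by six tenths of a point or more over the second half of the time

**The plateau.** Alder's feed ended at 50 h, and its readings from 3.00 d to 10.0 d stand level, so we average those 5: starting material 10.0%, target 56.4%.

**The constant.** Suppose one reagent takes up one starting material reversibly. Write f for the free share of starting material and b for the free reagent. Alder then has b = 115 mM, which gives K = 0.0783 mM⁻¹, the reacted share over the free share, divided by b: a lumped equilibrium constant.

**Maple's end.** For the maple flask, we first let all starting material react, so b = 58.5 mM and f = 17.9%. That hands reagent back, so b = 65.5 mM and f = 16.3%. We reckon conversion at 83.7%. Alder's target per reacted starting material, 62.7%, gives 52.5% target, and the unread remainder, which we take as isomer, is 31.2%.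

**The weak link.** Did alder stop at a balance, or for want of reagent? By 40.0 h maple had received 78.0 mM and lost 30.0 mM of starting material. Even at that ratio, alder's loss takes 91.2 mM, less than its 150 mM. On this reckoning alder did not stop for want of reagent, so we keep the balance.

**The forecast.** It says forward and back rates have come level, with conversion 84% (78% to 90%), target 52% (47% to 57%) and isomer 32% (27% to 37%), which is more than our remainder: “Equilibrium should arrive soon after feeding ends, well before 15 d.”

**The flask.** At 15 d, forward and back rates have come level: conversion 84.4%, target 52.0%, isomer 27.4%. Beside the isomer stands 5.00% of quenched substrate.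

    starting material + reagent ⇌ target (K = 50.0 L mol⁻¹, k = 4.90 × 10⁻⁴ L mol⁻¹ s⁻¹)
    starting material + reagent ⇌ isomer of the product (K = 26.4 L mol⁻¹, k = 2.07 × 10⁻⁴ L mol⁻¹ s⁻¹)
    starting material + protic impurity → quenched substrate (k = 0.00141 L mol⁻¹ s⁻¹)

**Once more.** A neighbouring flask, the same but with 59 mM of reagent, keeps 32.6 mM free at 15.0 d. K turns that into a free share of 28.2%, and that flask holds 27.2% starting material.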